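**Plan**
1. Retrosynthesis: after removal of two MOM ethers, the target is cut at the bond between the C6 carbonyl carbon and its α-CH2 (Grignard addition, then oxidation), at the aryl ether bond O1–C8a (intramolecular SNAr), at C4–C4a (Sonogashira coupling), and at the C8–prenyl bond together with the prenyl C=C (allyl Claisen rearrangement, then cross-metathesis).
2. Enabling feature: in the 2H-chromene, C8a (the ring carbon bonded to O1) lies para to C6, which carries the carbonyl group. With C6 as a formyl group and C8a as C–F, ring A is electrophilic exactly at the ether carbon, and the hindered O1–C2 linkage can be brought in as a tertiary alcohol.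
3. Forward order: ring A is bought fully substituted; the prenyl group goes onto its only free ortho carbon (future C8); the Z-alkenol arm is attached at the C–Br carbon (future C4a); the pyran ring closes by O1–C8a formation; the dihydrochalcone chain is then added at the aldehyde.
4. Stereochemistry: the target has no stereocentre. The only geometric requirement is the Z alkene of the cyclisation precursor, set by syn semi-hydrogenation; it becomes the endocyclic C3=C4 bond. The carbinol of step 9 is racemic and is oxidised away.

Key step: step 7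

Remark: atom labels (O1, C2 … C8a) follow the 2H-chromene numbering of the target throughout, also for the acyclic precursors; MOM = methoxymethyl.

**Step 1**
Reactants: 1 5-bromo-4-fluoro-2-hydroxybenzaldehyde; 2 allyl bromide
Product: 3 2-(allyloxy)-5-bromo-4-fluorobenzaldehyde
Conditions: K2CO3 (1.5 equiv), DMF, rt
Reagents that add atoms: none
Why: Williamson O-alkylation of the acidic, chelated phenol with a reactive allylic bromide; K2CO3 at room temperature is too mild to touch the aldehyde or the activated C–F bond.

**Step 2**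
Reactants: 3 2-(allyloxy)-5-bromo-4-fluorobenzaldehyde
Product: 5 3-allyl-5-bromo-4-fluoro-2-hydroxybenzaldehyde, via ortho-dienone 4 (not isolated)
Conditions: 1,2-dichlorobenzene, 185 °C, Ar
Reagents that add atoms: none
Why: Aromatic Claisen rearrangement ([3,3]-sigmatropic shift): of the two ortho carbons only C3 carries hydrogen, so dienone 4 formed there tautomerises to the chelated phenol, whereas migration to the formyl-bearing carbon is reversible and unproductive and the para carbon is blocked by bromine.

**Step 3**
Reactants: 5 3-allyl-5-bromo-4-fluoro-2-hydroxybenzaldehyde; 6 2-methylbut-2-ene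
Product: 7 5-bromo-4-fluoro-2-hydroxy-3-(3-methylbut-2-en-1-yl)benzaldehyde
Conditions: 6 (large excess), second-generation Grubbs catalyst RuCl2(=CHPh)(H2IMes)(PCy3) (3 mol%), CH2Cl2, 40 °C
Reagents that add atoms: none
Why: Olefin cross-metathesis of the terminal allyl group with excess 2-methylbut-2-ene, the standard way to turn an aryl allyl group into a prenyl group; the trisubstituted product does not react further and the ruthenium carbene tolerates aldehyde, phenol and aryl halides.

**Step 4**
Reactants: 7 5-bromo-4-fluoro-2-hydroxy-3-(3-methylbut-2-en-1-yl)benzaldehyde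
Product: 8 5-bromo-4-fluoro-2-(methoxymethoxy)-3-(3-methylbut-2-en-1-yl)benzaldehyde
Conditions: MOMCl (1.5 equiv), i-Pr2NEt (2 equiv), CH2Cl2, 0 °C to rt
Reagents that add atoms: chloromethyl methyl ether (MOMCl), COCCl
Why: Acetal-type O-alkylation (MOM protection) of the phenol with a hindered amine base; capping the C7 oxygen prevents phenoxide formation, which would deactivate ring A in step 7 and quench the Grignard reagent in step 9.

**Step 5**
Reactants: 8 5-bromo-4-fluoro-2-(methoxymethoxy)-3-(3-methylbut-2-en-1-yl)benzaldehyde; 9 2-methylbut-3-yn-2-ol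
Product: 10 4-fluoro-5-(3-hydroxy-3-methylbut-1-yn-1-yl)-2-(methoxymethoxy)-3-(3-methylbut-2-en-1-yl)benzaldehyde
Conditions: PdCl2(PPh3)2 (3 mol%), CuI (copper iodide, 5 mol%), Et3N, THF, 65 °C
Reagents that add atoms: none
Why: Sonogashira coupling: zerovalent palladium inserts only into the C–Br bond (C–F is inert), the copper acetylide of 9 transmetallates, and the trisubstituted prenyl alkene, the aldehyde and the MOM ether are spectators.

**Step 6**
Reactants: 10 4-fluoro-5-(3-hydroxy-3-methylbut-1-yn-1-yl)-2-(methoxymethoxy)-3-(3-methylbut-2-en-1-yl)benzaldehyde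
Product: 11 (Z)-4-fluoro-5-(3-hydroxy-3-methylbut-1-en-1-yl)-2-(methoxymethoxy)-3-(3-methylbut-2-en-1-yl)benzaldehyde
Conditions: H2 (1 atm), Pd/CaCO3 poisoned with Pb(OAc)2 (Lindlar catalyst), quinoline, EtOAc, rt, stopped after one equivalent of H2
Reagents that add atoms: none
Why: Lindlar semi-hydrogenation: syn delivery of H2 from the poisoned palladium surface to the alkyne gives the Z alkene, and the poisoned catalyst leaves the trisubstituted prenyl alkene, the aldehyde and the C–F bond alone.

**Step 7**
Reactants: 11 (Z)-4-fluoro-5-(3-hydroxy-3-methylbut-1-en-1-yl)-2-(methoxymethoxy)-3-(3-methylbut-2-en-1-yl)benzaldehyde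
Product: 13 7-(methoxymethoxy)-2,2-dimethyl-8-(3-methylbut-2-en-1-yl)-2H-chromene-6-carbaldehyde, via potassium alkoxide 12 (not isolated)
Conditions: KOt-Bu (1.1 equiv), THF, 0 °C to rt
Reagents that add atoms: potassium tert-butoxide, CC(C)(C)[O-].[K+] (its potassium sits only in the non-isolated alkoxide 12 and leaves as KF; no atom of it remains in 13)
Why: tert-Butoxide deprotonates the tertiary allylic alcohol to alkoxide 12, whose oxygen is held over C8a by the Z double bond; attack at C8a and expulsion of fluoride (addition–elimination SNAr, with the negative charge of the Meisenheimer-type transition structure delocalised into the para C6 formyl group) forms the O1–C8a bond. The closest known reaction type is the intramolecular displacement of fluoride from 4-fluorobenzaldehydes, 4-fluoroaryl ketones and nitriles by pendant alkoxides, which gives chromans and related benzo-fused cyclic ethers. The pyran ring (O1, C2, C3, C4, C4a, C8a) closes in a six-membered mode, formally 6-exo-trig if the C8a=C8 bond of the arene is taken as the accepting π bond. No stereocentre is created; the one stereochemical requirement is the Z geometry of the tether fixed in step 6, because the E isomer cannot reach C8a. The step needs attack at C8a in preference to the formyl carbon and an electron-poor ring: the aldehyde has no α-hydrogen and adds the hindered tertiary alkoxide only reversibly, the C7 oxygen is capped as its MOM ether so that no deactivating phenoxide can form, and fluoride is the only leaving group on the ring. One equivalent of base in THF at or below room temperature should leave the benzylic-allylic CH2 of the prenyl group untouched.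

**Step 8**
Reactants: 14 4-(2-bromoethyl)phenol
Product: 15 1-(2-bromoethyl)-4-(methoxymethoxy)benzene
Conditions: MOMCl (1.3 equiv), i-Pr2NEt (1.8 equiv), CH2Cl2, 0 °C to rt
Reagents that add atoms: chloromethyl methyl ether (MOMCl), COCCl
Why: MOM protection of the phenol under non-nucleophilic amine conditions, which avoid phenoxide-driven loss of the primary bromide; the resulting acetal is inert to magnesium and to the Grignard reagent.

**Step 9**
Reactants: 15 1-(2-bromoethyl)-4-(methoxymethoxy)benzene; 13 7-(methoxymethoxy)-2,2-dimethyl-8-(3-methylbut-2-en-1-yl)-2H-chromene-6-carbaldehyde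
Product: 17 1-[7-(methoxymethoxy)-2,2-dimethyl-8-(3-methylbut-2-en-1-yl)-2H-chromen-6-yl]-3-[4-(methoxymethoxy)phenyl]propan-1-ol (racemic), via Grignard reagent 16 (not isolated)
Conditions: 15, Mg turnings (iodine-activated), THF, 40 °C; then 13, THF, −20 to 0 °C; H2O quench, sat. aq NH4Cl work-up
Reagents that add atoms: magnesium, [Mg] (held only in the non-isolated Grignard reagent 16; no atom of it remains in 17)
Why: Grignard reaction: magnesium inserts into the primary C–Br bond to give 16, which adds 1,2 to the non-enolisable aldehyde (the ortho MOM oxygen can chelate magnesium); the new carbinol centre forms without control as a racemate and is removed by the oxidation in step 10.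

**Step 10**
Reactants: 17 1-[7-(methoxymethoxy)-2,2-dimethyl-8-(3-methylbut-2-en-1-yl)-2H-chromen-6-yl]-3-[4-(methoxymethoxy)phenyl]propan-1-ol
Product: 18 1-[7-(methoxymethoxy)-2,2-dimethyl-8-(3-methylbut-2-en-1-yl)-2H-chromen-6-yl]-3-[4-(methoxymethoxy)phenyl]propan-1-one
Conditions: Dess–Martin periodinane (1.3 equiv), NaHCO3 (3 equiv), CH2Cl2, 0 °C to rt
Reagents that add atoms: none
Why: Dess–Martin oxidation of a secondary benzylic alcohol to the aryl ketone under buffered, near-neutral conditions that do not touch the prenyl or chromene double bonds or the MOM acetals and do not ionise the electron-rich benzylic alcohol.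

**Step 11**
Reactants: 18 1-[7-(methoxymethoxy)-2,2-dimethyl-8-(3-methylbut-2-en-1-yl)-2H-chromen-6-yl]-3-[4-(methoxymethoxy)phenyl]propan-1-one
Product: 19 1-[7-hydroxy-2,2-dimethyl-8-(3-methylbut-2-en-1-yl)-2H-chromen-6-yl]-3-(4-hydroxyphenyl)propan-1-one (CNP0163015.0)
Conditions: 3 M aq HCl, MeOH, 40 °C
Reagents that add atoms: none
Why: Acid-catalysed transacetalisation (MOM ether cleavage) in methanol: the C7 ether is assisted by the neighbouring carbonyl and the freed C7 hydroxyl is held in a hydrogen bond to the ketone, which disfavours its acid-catalysed addition to the prenyl group, while the remote aryl MOM ether cleaves at the same moderate acidity.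

**Compound list**
1 | 5-bromo-4-fluoro-2-hydroxybenzaldehyde | O=Cc1cc(Br)c(F)cc1O | starting material
2 | allyl bromide | C=CCBr | starting material
3 | 2-(allyloxy)-5-bromo-4-fluorobenzaldehyde | O=Cc1cc(Br)c(F)cc1OCC=C | intermediate
4 | ortho-dienone (5-allyl-3-bromo-4-fluoro-6-oxocyclohexa-1,3-diene-1-carbaldehyde, racemic, not isolated) | O=CC1=CC(Br)=C(F)C(CC=C)C1=O | intermediate
5 | 3-allyl-5-bromo-4-fluoro-2-hydroxybenzaldehyde | O=Cc1cc(Br)c(F)c(CC=C)c1O | intermediate
6 | 2-methylbut-2-ene | CC=C(C)C | starting material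
7 | 5-bromo-4-fluoro-2-hydroxy-3-(3-methylbut-2-en-1-yl)benzaldehyde | O=Cc1cc(Br)c(F)c(CC=C(C)C)c1O | intermediate
8 | 5-bromo-4-fluoro-2-(methoxymethoxy)-3-(3-methylbut-2-en-1-yl)benzaldehyde | COCOc1c(C=O)cc(Br)c(F)c1CC=C(C)C | intermediate
9 | 2-methylbut-3-yn-2-ol | C#CC(C)(C)O | starting material
10 | 4-fluoro-5-(3-hydroxy-3-methylbut-1-yn-1-yl)-2-(methoxymethoxy)-3-(3-methylbut-2-en-1-yl)benzaldehyde | CC(C)(O)C#Cc1cc(C=O)c(OCOC)c(CC=C(C)C)c1F | intermediate
11 | (Z)-4-fluoro-5-(3-hydroxy-3-methylbut-1-en-1-yl)-2-(methoxymethoxy)-3-(3-methylbut-2-en-1-yl)benzaldehyde | CC(C)(O)/C=C\c1cc(C=O)c(OCOC)c(CC=C(C)C)c1F | intermediate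
12 | potassium alkoxide of 11 (potassium (Z)-4-[2-fluoro-5-formyl-4-(methoxymethoxy)-3-(3-methylbut-2-en-1-yl)phenyl]-2-methylbut-3-en-2-olate, not isolated) | CC(C)([O-])/C=C\c1cc(C=O)c(OCOC)c(CC=C(C)C)c1F.[K+] | intermediate
13 | 7-(methoxymethoxy)-2,2-dimethyl-8-(3-methylbut-2-en-1-yl)-2H-chromene-6-carbaldehyde | COCOc1c(C=O)cc2C=CC(C)(C)Oc2c1CC=C(C)C | intermediate
14 | 4-(2-bromoethyl)phenol | Oc1ccc(CCBr)cc1 | starting material
15 | 1-(2-bromoethyl)-4-(methoxymethoxy)benzene | COCOc1ccc(CCBr)cc1 | intermediate
16 | Grignard reagent ({2-[4-(methoxymethoxy)phenyl]ethyl}magnesium bromide, not isolated) | COCOc1ccc(CC[Mg]Br)cc1 | intermediate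
17 | 1-[7-(methoxymethoxy)-2,2-dimethyl-8-(3-methylbut-2-en-1-yl)-2H-chromen-6-yl]-3-[4-(methoxymethoxy)phenyl]propan-1-ol (racemic) | COCOc1ccc(CCC(O)c2cc3C=CC(C)(C)Oc3c(CC=C(C)C)c2OCOC)cc1 | intermediate
18 | 1-[7-(methoxymethoxy)-2,2-dimethyl-8-(3-methylbut-2-en-1-yl)-2H-chromen-6-yl]-3-[4-(methoxymethoxy)phenyl]propan-1-one | COCOc1ccc(CCC(=O)c2cc3C=CC(C)(C)Oc3c(CC=C(C)C)c2OCOC)cc1 | intermediate
19 | 1-[7-hydroxy-2,2-dimethyl-8-(3-methylbut-2-en-1-yl)-2H-chromen-6-yl]-3-(4-hydroxyphenyl)propan-1-one (no stereocentre) | CC(C)=CCc1c(O)c(C(=O)CCc2ccc(O)cc2)cc2c1OC(C)(C)C=C2 | target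

**Step count**
Total steps: 11. Longest linear sequence: 10 steps (steps 1–7 and 9–11, from 1); step 8 is a one-step side branch.

**Steps most likely to fail**

Step 7 (ring closure). What may go wrong: tert-butoxide or the substrate alkoxide adds to the formyl carbon and the aldehyde is then lost by base-induced hydride transfer; fluoride displacement at the doubly ortho-substituted C8a is too slow at temperatures the aldehyde tolerates; the prenyl double bond migrates under base. Fallback: exchange the activating group for a nitrile, which is comparably para-activating but inert to alkoxide, so that hotter and more basic conditions become usable. Setting out from bromide 8, condensation with NH2OH·HCl/NaOAc in EtOH would give 5-bromo-4-fluoro-2-(methoxymethoxy)-3-(3-methylbut-2-en-1-yl)benzaldehyde oxime F1. Dehydration with 1,1'-carbonyldiimidazole in CH2Cl2 would give 5-bromo-4-fluoro-2-(methoxymethoxy)-3-(3-methylbut-2-en-1-yl)benzonitrile F2. Sonogashira coupling with 9 under the conditions of step 5 would give the alkynol nitrile F3, and Lindlar semi-hydrogenation as in step 6 the Z-alkenol nitrile F4. KOt-Bu in DMF at 25–70 °C should close the same O1–C8a bond to give 7-(methoxymethoxy)-2,2-dimethyl-8-(3-methylbut-2-en-1-yl)-2H-chromene-6-carbonitrile F5. Addition of Grignard reagent 16 (CuBr·SMe2 cat., THF, reflux) would give the ketimine F6, whose brief hydrolysis with cold dilute aqueous HCl would deliver ketone 18. The fallback thus rejoins the route at 18 and makes steps 9 and 10 unnecessary.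

Step 11 (global deprotection). What may go wrong: the acidity needed to cleave the non-chelated aryl MOM ether also protonates the prenyl double bond, so that the freed C7 hydroxyl adds across it to form a chroman ring, or the 2H-chromene is hydrated or opened. Fallback: carry the remote phenol as a fluoride-labile silyl ether, so that only the carbonyl-assisted C7 MOM ether needs acid, and then only weak acid. Setting out from phenol 14, TBSCl/imidazole (DMF, rt) would give tert-butyl[4-(2-bromoethyl)phenoxy]dimethylsilane F8. Its Grignard reagent, {2-[4-(tert-butyldimethylsilyloxy)phenyl]ethyl}magnesium bromide F9 (Mg, THF), would be added to aldehyde 13 to give the silyl-protected carbinol F10. Dess–Martin oxidation would give the silyl-protected ketone F11. TBAF buffered with AcOH (THF, 0 °C) would free the remote phenol to give the mono-MOM ketone F12. PPTS in MeOH at 45 °C should then remove the C7 MOM ether and give target 19, where the fallback rejoins the route.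

Step 6 (semi-hydrogenation). What may go wrong: hydrogen uptake does not stop at the alkene, or the Z alkene isomerises to E on the catalyst surface, giving material that cannot cyclise. Fallback: make the E alkene directly and invert its geometry with light. Setting out from bromide 8, Heck coupling with commercial 2-methylbut-3-en-2-ol (Pd(OAc)2, P(o-tol)3, Et3N, MeCN, 90 °C) would give (E)-4-fluoro-5-(3-hydroxy-3-methylbut-1-en-1-yl)-2-(methoxymethoxy)-3-(3-methylbut-2-en-1-yl)benzaldehyde F7. Triplet-sensitised E-to-Z isomerisation (Ir(ppy)3, tris(2-phenylpyridinato)iridium, 1 mol%, blue LED, MeCN, rt) should enrich the Z isomer 11, because the twisted Z styrene is excited less efficiently than the planar E isomer. Unchanged F7 would be recycled, and any E isomer carried forward cannot cyclise in step 7 and should separate from 13. The fallback rejoins the route at 11.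

**Further compounds**
F1 | step 7 | (E)-5-bromo-4-fluoro-2-(methoxymethoxy)-3-(3-methylbut-2-en-1-yl)benzaldehyde oxime | COCOc1c(/C=N/O)cc(Br)c(F)c1CC=C(C)C
F2 | step 7 | 5-bromo-4-fluoro-2-(methoxymethoxy)-3-(3-methylbut-2-en-1-yl)benzonitrile | COCOc1c(C#N)cc(Br)c(F)c1CC=C(C)C
F3 | step 7 | 4-fluoro-5-(3-hydroxy-3-methylbut-1-yn-1-yl)-2-(methoxymethoxy)-3-(3-methylbut-2-en-1-yl)benzonitrile | CC(C)(O)C#Cc1cc(C#N)c(OCOC)c(CC=C(C)C)c1F
F4 | step 7 | (Z)-4-fluoro-5-(3-hydroxy-3-methylbut-1-en-1-yl)-2-(methoxymethoxy)-3-(3-methylbut-2-en-1-yl)benzonitrile | CC(C)(O)/C=C\c1cc(C#N)c(OCOC)c(CC=C(C)C)c1F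
F5 | step 7 | 7-(methoxymethoxy)-2,2-dimethyl-8-(3-methylbut-2-en-1-yl)-2H-chromene-6-carbonitrile | COCOc1c(C#N)cc2C=CC(C)(C)Oc2c1CC=C(C)C
F6 | step 7 | 1-[7-(methoxymethoxy)-2,2-dimethyl-8-(3-methylbut-2-en-1-yl)-2H-chromen-6-yl]-3-[4-(methoxymethoxy)phenyl]propan-1-imine | COCOc1ccc(CCC(=N)c2cc3C=CC(C)(C)Oc3c(CC=C(C)C)c2OCOC)cc1
F7 | step 6 | (E)-4-fluoro-5-(3-hydroxy-3-methylbut-1-en-1-yl)-2-(methoxymethoxy)-3-(3-methylbut-2-en-1-yl)benzaldehyde | CC(C)(O)/C=C/c1cc(C=O)c(OCOC)c(CC=C(C)C)c1F
F8 | step 11 | tert-butyl[4-(2-bromoethyl)phenoxy]dimethylsilane | CC(C)(C)[Si](C)(C)Oc1ccc(CCBr)cc1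
F9 | step 11 | {2-[4-(tert-butyldimethylsilyloxy)phenyl]ethyl}magnesium bromide | CC(C)(C)[Si](C)(C)Oc1ccc(CC[Mg]Br)cc1
F10 | step 11 | 3-[4-(tert-butyldimethylsilyloxy)phenyl]-1-[7-(methoxymethoxy)-2,2-dimethyl-8-(3-methylbut-2-en-1-yl)-2H-chromen-6-yl]propan-1-ol (racemic) | CC(C)(C)[Si](C)(C)Oc1ccc(CCC(O)c2cc3C=CC(C)(C)Oc3c(CC=C(C)C)c2OCOC)cc1
F11 | step 11 | 3-[4-(tert-butyldimethylsilyloxy)phenyl]-1-[7-(methoxymethoxy)-2,2-dimethyl-8-(3-methylbut-2-en-1-yl)-2H-chromen-6-yl]propan-1-one | CC(C)(C)[Si](C)(C)Oc1ccc(CCC(=O)c2cc3C=CC(C)(C)Oc3c(CC=C(C)C)c2OCOC)cc1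
F12 | step 11 | 3-(4-hydroxyphenyl)-1-[7-(methoxymethoxy)-2,2-dimethyl-8-(3-methylbut-2-en-1-yl)-2H-chromen-6-yl]propan-1-one | COCOc1c(C(=O)CCc2ccc(O)cc2)cc2C=CC(C)(C)Oc2c1CC=C(C)C
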